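## Retrosynthetic overview
1. 14 ⇒ 10: remove the MOM group and return the C8 prenyl group to O5 (retro para-Claisen–Cope). The prenyl group first protects the 5-OH and then becomes the C8 substituent.
2. 10 ⇒ 6: remove the 3-OH (C3 oxygenation of the flavanone 3-hydroxylase type, anti to the aryl group). Then open O1–C2 (6-endo oxa-Michael of the chalcone isomerase type, catalyst-controlled). Both are run forward in one flask.
3. 6 ⇒ 3 + 5 (Claisen–Schmidt); 3 ⇒ 1 + 2 (mono-O-prenylation of a symmetric diol); 5 ⇒ 4 (MOM ether).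
4. Ring order: rings A and B are bought as arenes. The only ring made is the pyranone ring C (step 4), closed from the open chalcone as in the plant.

Assumption: the quinidine-derived thiourea is taken to give the (2S)-flavanone, by analogy with its additions to chalcones; if the sense is opposite, the quinine-derived pseudo-enantiomer is used and nothing else changes.

## Route

Step 1
Reactants: 1 1-(2,6-dihydroxy-4-methoxyphenyl)ethanone; 2 3-methylbut-2-en-1-ol (prenol)
Product: 3 1-[2-hydroxy-4-methoxy-6-(3-methylbut-2-enyloxy)phenyl]ethanone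
Conditions: 2 (1.05 equiv), PPh3 (1.1 equiv), DIAD (1.1 equiv), THF, 0 °C → rt
Reagents that add atoms: none
Why: Mitsunobu etherification puts the prenyl group on oxygen only (no C-prenylation, which plagues phenoxide/prenyl halide chemistry on phloroglucinol rings), the two OH groups of 1 are equivalent so only one mono-ether can form, and the remaining OH is tied up in a hydrogen bond to the ketone and reacts far more slowly; no stereocentre is formed.

Step 2
Reactants: 4 vanillin
Product: 5 3-methoxy-4-(methoxymethoxy)benzaldehyde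
Conditions: MOMCl (1.2 equiv), K2CO3, acetone, 0 °C → rt
Reagents that add atoms: chloromethyl methyl ether, COCCl
Why: Williamson-type O-alkylation of the vanillin phenoxide with the very reactive α-chloro ether; the MOM group is needed because a free 4-OH would deactivate the aldehyde and later the enone as a phenoxide and would labilise C2 through a quinone methide, and it survives KOH, amines, TMSOTf/Et3N, DMDO and Eu(III).

Step 3
Reactants: 3 1-[2-hydroxy-4-methoxy-6-(3-methylbut-2-enyloxy)phenyl]ethanone; 5 3-methoxy-4-(methoxymethoxy)benzaldehyde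
Product: 6 (E)-1-[2-hydroxy-4-methoxy-6-(3-methylbut-2-enyloxy)phenyl]-3-[3-methoxy-4-(methoxymethoxy)phenyl]prop-2-en-1-one
Conditions: KOH (10 equiv), EtOH–H2O, rt, 48 h; then cold 1 M HCl to pH 5–6; crystallise
Reagents that add atoms: none
Why: Claisen–Schmidt condensation (aldol addition then E1cB loss of water) gives the conjugated (E)-enone, and in strong base the product is parked as the ring-open chalcone phenoxide, so a cold, weakly acidic quench and crystallisation deliver 6 free of racemic flavanone.

Step 4 (key step)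
Reactants: 6 (E)-2'-hydroxy-4'-methoxy-6'-prenyloxy-3-methoxy-4-(methoxymethoxy)chalcone
Product: 10 (2R,3R)-3-hydroxy-7-methoxy-2-[3-methoxy-4-(methoxymethoxy)phenyl]-5-(3-methylbut-2-enyloxy)chroman-4-one, via (2S)-flavanone 7 (not isolated), via TMS enol ether 8 (not isolated), via 3-O-TMS ketone 9 (not isolated)
Conditions: (i) quinidine-derived 9-epi-amino N-[3,5-(CF3)2C6H3]thiourea (10 mol %), PhMe, 0 °C → rt; (ii) Et3N, TMSOTf, −20 °C, then filtration through Et3N-deactivated SiO2 and concentration; (iii) DMDO (1.1 equiv), CH2Cl2–acetone, −78 → −40 °C; (iv) citric acid (cat.), MeOH, 0 °C; recrystallise 10 to raise the ee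
Reagents that add atoms: dimethyldioxirane, CC1(C)OO1 (the C3 oxygen); trimethylsilyl triflate, C[Si](C)(C)OS(=O)(=O)C(F)(F)F (its Me3Si group is present only in 8 and 9)
Why: Proposed new method: this is a one-flask mimic of chalcone isomerase and flavanone 3-hydroxylase in which the quinuclidine of the bifunctional catalyst deprotonates the 2'-OH while the thiourea binds the enone carbonyl, so the phenoxide adds 6-endo-trig to one face of Cβ and sets C2 as S (the 6'-prenyloxy group twists the aryl ketone out of plane, which speeds closure, and leaves only one nucleophilic OH); because this oxa-Michael addition is reversible, the flavanone is not isolated but frozen by soft enolisation (no free enolate, hence no E1cB ring opening) as the 2H-chromene silyl enol ether, whose Rubottom oxidation takes place on the face anti to the 2-aryl group and, after 1,4-silyl shift and methanolysis, sets C3 trans to C2 (2R,3R), the electron-rich enol ether reacting much faster with DMDO than the inductively deactivated alkene of the allylic aryl ether; the closest known reaction types are the cinchona-thiourea intramolecular oxa-Michael cyclisation of 2'-hydroxychalcones (high ee secured so far mainly for α-ester-activated chalcones) and the Rubottom oxidation of flavanone silyl enol ethers to trans-3-hydroxyflavanones.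

Step 5
Reactants: 10 (2R,3R)-3-hydroxy-7-methoxy-2-[3-methoxy-4-(methoxymethoxy)phenyl]-5-(3-methylbut-2-enyloxy)chroman-4-one
Product: 14 (2R,3R)-3,5-dihydroxy-2-(4-hydroxy-3-methoxyphenyl)-7-methoxy-8-(3-methylbut-2-enyl)chroman-4-one, via ortho-dienone 11 (not isolated), via para-dienone 12 (not isolated), via 4'-O-MOM ether 13 (not isolated)
Conditions: Eu(fod)3 (10 mol %), CHCl3, 65 °C (sealed), 24 h; then MeOH, conc. HCl (to ca. 1 M), 40 °C, 2 h
Reagents that add atoms: none
Why: Eu(III) held between C4=O and O5 triggers the aromatic Claisen rearrangement to C6 (the only free ortho carbon), the crowded 6-(1,1-dimethylallyl) dienone passes the group on by a Cope rearrangement to C8 and enolises to the hydrogen-bonded 5-OH phenol (para-Claisen–Cope sequence known for 5-O-prenyl flavanones and flavonols), after which acid-catalysed acetal methanolysis removes the MOM group; C2 and C3 are not touched, the C3 carbinol would steer any reversible C2–O1 opening back to the more stable trans isomer, and the C8 prenyl group has no free ortho OH with which to close a chroman.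

## Compound list
1 | 1-(2,6-dihydroxy-4-methoxyphenyl)ethanone | CC(=O)c1c(O)cc(OC)cc1O | starting material
2 | 3-methylbut-2-en-1-ol (prenol) | CC(C)=CCO | starting material
3 | 1-[2-hydroxy-4-methoxy-6-(3-methylbut-2-enyloxy)phenyl]ethanone | CC(=O)c1c(O)cc(OC)cc1OCC=C(C)C | intermediate
4 | vanillin | COc1cc(C=O)ccc1O | starting material
5 | 3-methoxy-4-(methoxymethoxy)benzaldehyde | COCOc1ccc(C=O)cc1OC | intermediate
6 | (E)-1-[2-hydroxy-4-methoxy-6-(3-methylbut-2-enyloxy)phenyl]-3-[3-methoxy-4-(methoxymethoxy)phenyl]prop-2-en-1-one | COCOc1ccc(/C=C/C(=O)c2c(O)cc(OC)cc2OCC=C(C)C)cc1OC | intermediate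
7 | (2S)-7-methoxy-2-[3-methoxy-4-(methoxymethoxy)phenyl]-5-(3-methylbut-2-enyloxy)chroman-4-one | COc1cc([C@H]2Oc3cc(OC)cc(OCC=C(C)C)c3C(=O)C2)ccc1OCOC | intermediate
8 | (2S)-7-methoxy-2-[3-methoxy-4-(methoxymethoxy)phenyl]-5-(3-methylbut-2-enyloxy)-4-(trimethylsilyloxy)-2H-chromene | COc1cc([C@H]2Oc3cc(OC)cc(OCC=C(C)C)c3C(O[Si](C)(C)C)=C2)ccc1OCOC | intermediate
9 | (2R,3R)-7-methoxy-2-[3-methoxy-4-(methoxymethoxy)phenyl]-5-(3-methylbut-2-enyloxy)-3-(trimethylsilyloxy)chroman-4-one | COc1cc([C@H]2Oc3cc(OC)cc(OCC=C(C)C)c3C(=O)[C@@H]2O[Si](C)(C)C)ccc1OCOC | intermediate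
10 | (2R,3R)-3-hydroxy-7-methoxy-2-[3-methoxy-4-(methoxymethoxy)phenyl]-5-(3-methylbut-2-enyloxy)chroman-4-one | COc1cc([C@H]2Oc3cc(OC)cc(OCC=C(C)C)c3C(=O)[C@@H]2O)ccc1OCOC | intermediate
11 | ortho-dienone: (2R,3R)-3-hydroxy-7-methoxy-2-[3-methoxy-4-(methoxymethoxy)phenyl]-6-(2-methylbut-3-en-2-yl)-2,3-dihydro-6H-chromene-4,5-dione (C6 epimers) | COc1cc([C@H]2OC3=C(C(=O)[C@@H]2O)C(=O)C(C(C)(C)C=C)C(OC)=C3)ccc1OCOC | intermediate
12 | para-dienone: (2R,3R)-3-hydroxy-7-methoxy-2-[3-methoxy-4-(methoxymethoxy)phenyl]-8-(3-methylbut-2-enyl)-2,3-dihydro-8H-chromene-4,5-dione (C8 epimers) | COc1cc([C@H]2OC3=C(C(=O)[C@@H]2O)C(=O)C=C(OC)C3CC=C(C)C)ccc1OCOC | intermediate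
13 | (2R,3R)-3,5-dihydroxy-7-methoxy-2-[3-methoxy-4-(methoxymethoxy)phenyl]-8-(3-methylbut-2-enyl)chroman-4-one | COc1cc([C@H]2Oc3c(CC=C(C)C)c(OC)cc(O)c3C(=O)[C@@H]2O)ccc1OCOC | intermediate
14 | (2R,3R)-3,5-dihydroxy-2-(4-hydroxy-3-methoxyphenyl)-7-methoxy-8-(3-methylbut-2-enyl)chroman-4-one | COc1cc([C@H]2Oc3c(CC=C(C)C)c(OC)cc(O)c3C(=O)[C@@H]2O)ccc1O | target

## Step count and risks
Total step count: 5. Longest linear sequence: 4 (steps 1, 3, 4, 5; step 2 is the side branch).

**Step 4 is the most likely to fail.** The chalcone is unactivated and has an electron-rich B ring, so the ee may be only moderate. The chalcone/flavanone equilibrium may stop short of full conversion. DMDO may also touch the prenyl ether.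

The fallback takes the absolute configuration from a reagent-controlled epoxidation instead of from the ring closure.
- It sets out from 6. The 2'-OH is silylated (TIPSOTf, 2,6-lutidine) to give the 2'-O-triisopropylsilyl chalcone F1.
- Nucleophilic Juliá–Colonna epoxidation (poly-L-leucine, urea·H2O2, DBU, THF) attacks only the enone and gives the (αR,βS)-epoxy ketone F2.
- TBAF/AcOH frees the phenol, which opens the epoxide 6-endo at the benzylic carbon with inversion, while the Cα–O bond becomes the 3-OH with retention.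
- The product is 10, where the route is rejoined.

**Step 5 is next.** The rearrangement may stop at the aromatised 6-(1,1-dimethylallyl) phenol, or the prenyl group may be lost.

The fallback puts the prenyl group on carbon before the ring is made.
- It sets out from 1. C-alkylation with prenyl bromide in aqueous KOH gives 1-[2,6-dihydroxy-4-methoxy-3-(3-methylbut-2-enyl)phenyl]ethanone F3.
- MOMCl/iPr2NEt caps the less hindered OH, remote from the prenyl group, and gives the 6-O-MOM acetophenone F4.
- Claisen–Schmidt condensation with 5 gives the 3'-prenyl chalcone F5.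
- The sequence of step 4 then gives the (2S)-8-prenylflavanone F6 and its TMS enol ether F7.
- Oxidation of F7 gives the 3-O-TMS 8-prenyl ketone F8. Here 2-(phenylsulfonyl)-3-phenyloxaziridine replaces DMDO, because the C-prenyl alkene is more electron-rich.
- HCl/MeOH strips the TMS group and both MOM groups, and the route is rejoined at 14.

**Step 1 is third.** The reaction may give the bis-ether, stop short of full conversion, or give a product that is hard to separate from Ph3PO.

The fallback replaces selective mono-alkylation by exhaustive alkylation followed by chelation-controlled mono-cleavage.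
- It sets out from 1. Excess prenol/PPh3/DIAD gives the 2,6-bis(prenyl ether) F9.
- MgBr2·OEt2 (1.1 equiv, toluene–Et2O, rt) binds the ketone and one ortho ether oxygen and cleaves only that prenyl group.
- The resulting magnesium phenoxide chelate shields the second ether, and work-up gives 3, where the route is rejoined.

## Further compounds
F1 | step 4 | (E)-1-[4-methoxy-6-(3-methylbut-2-enyloxy)-2-(triisopropylsilyloxy)phenyl]-3-[3-methoxy-4-(methoxymethoxy)phenyl]prop-2-en-1-one | COCOc1ccc(/C=C/C(=O)c2c(O[Si](C(C)C)(C(C)C)C(C)C)cc(OC)cc2OCC=C(C)C)cc1OC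
F2 | step 4 | (αR,βS)-trans-epoxide of F1 | O=C(c1c(O[Si](C(C)C)(C(C)C)C(C)C)cc(OC)cc1OCC=C(C)C)[C@@H]1O[C@H]1c1ccc(OCOC)c(OC)c1
F3 | step 5 | 1-[2,6-dihydroxy-4-methoxy-3-(3-methylbut-2-enyl)phenyl]ethanone | CC(=O)c1c(O)cc(OC)c(CC=C(C)C)c1O
F4 | step 5 | 1-[2-hydroxy-4-methoxy-6-(methoxymethoxy)-3-(3-methylbut-2-enyl)phenyl]ethanone | CC(=O)c1c(OCOC)cc(OC)c(CC=C(C)C)c1O
F5 | step 5 | (E)-1-[2-hydroxy-4-methoxy-6-(methoxymethoxy)-3-(3-methylbut-2-enyl)phenyl]-3-[3-methoxy-4-(methoxymethoxy)phenyl]prop-2-en-1-one | COCOc1ccc(/C=C/C(=O)c2c(OCOC)cc(OC)c(CC=C(C)C)c2O)cc1OC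
F6 | step 5 | (2S)-7-methoxy-5-(methoxymethoxy)-2-[3-methoxy-4-(methoxymethoxy)phenyl]-8-(3-methylbut-2-enyl)chroman-4-one | COc1cc([C@H]2Oc3c(CC=C(C)C)c(OC)cc(OCOC)c3C(=O)C2)ccc1OCOC
F7 | step 5 | (2S)-4-(trimethylsilyloxy)-2H-chromene derived from F6 | COc1cc([C@H]2Oc3c(CC=C(C)C)c(OC)cc(OCOC)c3C(O[Si](C)(C)C)=C2)ccc1OCOC
F8 | step 5 | (2R,3R)-3-(trimethylsilyloxy) derivative of F6 | COc1cc([C@H]2Oc3c(CC=C(C)C)c(OC)cc(OCOC)c3C(=O)[C@@H]2O[Si](C)(C)C)ccc1OCOC
F9 | step 1 | 1-[4-methoxy-2,6-bis(3-methylbut-2-enyloxy)phenyl]ethanone | CC(=O)c1c(OCC=C(C)C)cc(OC)cc1OCC=C(C)C
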